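**Strategy.** Ring numbering: C1 = quaternary epoxide carbon (CH2OBz), C2 and C3 = CHOAc, C4 and C5 = CHOH, C6 = epoxide CH. The cyclohexane ring is cut into two achiral C3 units: C2–C3–C4 is a dihydroxyacetone unit (2-phenyl-1,3-dioxan-5-one, C3 = ketone) and C5–C6–C1 is an ynal. One amine-catalysed Michael/aldol α,α′-annulation joins C2 to the alkyne terminus (C1–C2) and C4 to the aldehyde (C4–C5). It exploits the 1,3-cis C2/C4 oxygens flanking C3: the acetal bridge makes both α-carbons bridgeheads, so the hydroxy-enone cannot dehydrate or aromatise, and it carries the C6=C1 alkene for a late hydroxyl-directed epoxidation.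

Key step: step 3

Remark: α is the ring face of the C2 and C4 oxygens (and of the epoxide oxygen), β the opposite face. The sense of induction in step 3 is assigned from the usual enamine model for (S)-pyrrolidine catalysts and from enamine desymmetrisations of 4-substituted cyclohexanones; the antipodal catalyst is equally available.

Step 1
Reactants: 1 but-2-yne-1,4-diol
Product: 2 monobenzoate (4-hydroxybut-2-yn-1-yl benzoate)
Conditions: BzCl added dropwise to the diol kept in excess, pyridine, THF, 0 °C
Reagents that add atoms: benzoyl chloride, O=C(Cl)c1ccccc1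
Why: O-acylation of a symmetric diol kept in excess keeps dibenzoylation low, and unreacted diol is removed by aqueous washing.

Step 2
Reactants: 2 monobenzoate (4-hydroxybut-2-yn-1-yl benzoate)
Product: 3 ynal (4-oxobut-2-yn-1-yl benzoate)
Conditions: MnO2, CH2Cl2, rt; used at once
Reagents that add atoms: none
Why: MnO2 oxidation of a propargylic alcohol stops at the aldehyde and leaves the benzoate untouched.

Step 3
Reactants: 3 ynal (4-oxobut-2-yn-1-yl benzoate); 4 ketone (2-phenyl-1,3-dioxan-5-one)
Product: 6 bicyclic hydroxy-enone [(1R,3R,5S,8S)-8-hydroxy-9-oxo-3-phenyl-2,4-dioxabicyclo[3.3.1]non-6-en-6-yl]methyl benzoate, via keto-enal 5 (not isolated)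
Conditions: 1-[3,5-bis(trifluoromethyl)phenyl]-3-[(2S)-pyrrolidin-2-ylmethyl]thiourea (20 mol %), PhCO2H (20 mol %), wet CHCl3, 0 °C → rt; the ynal added slowly by syringe pump to the ketone and catalyst
Reagents that add atoms: none
Why: Proposed new method: the pyrrolidine of the catalyst turns the ketone into an enamine whose β-carbon adds to the alkyne terminus of the hydrogen-bond-activated ynal (C1–C2), and the keto-enal 5 so formed, after E/Z equilibration through its dienol, closes by attack of the α′-enol or enamine carbon on the aldehyde (C4–C5) in a net 1:1 addition that retains every atom of both partners; the closest known reactions are the Stork–Landesman α,α′-annulation of cyclic ketone enamines with acrolein and amine-catalysed Michael/aldol [3+3] annulations of cyclic ketones with enones, here extended to an ynal. The carbocycle closes in a 6-(enolendo)-exo-trig aldol across the dioxanone, so both new bonds must be axial and cis on the face of the acetal hydrogen, which fixes C2–O and C4–O cis and the phenyl group exo. The absolute configuration is expected to be set in the Michael step, in which the (S)-catalyst desymmetrises the enantiotopic α-carbons of the ketone (attack trans to the equatorial phenyl, as in enamine desymmetrisations of 4-substituted cyclohexanones); the acetal carbon records this choice, so later epimerisation at C2 cannot erode it. C5–OH should be axial and trans to C4–O through a hydrogen-bonded closed transition state that holds the aldehyde oxygen gauche to the C3 carbonyl. The step needs 1,4- rather than 1,2-addition to the ynal, favoured by the soft enamine and the reversibility of the aldol, and it must stop at the β-hydroxy ketone: dehydration, alkene migration into conjugation and aromatisation, the usual fate of ketone/ynal [3+3] adducts, are blocked because C2 and C4 are bridgeheads (Bredt strain).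

Step 4
Reactants: 6 bicyclic hydroxy-enone
Product: 7 bicyclic keto ketal ether (C5–O-(2-methoxypropan-2-yl) ether of the hydroxy-enone)
Conditions: 2-methoxypropene, PPTS (cat.), CH2Cl2, 0 °C
Reagents that add atoms: 2-methoxypropene, COC(C)=C
Why: Acid-catalysed addition of the C5 hydroxyl to the enol ether (mixed ketal formation) masks C5–OH without a new stereocentre and without base that could trigger retro-aldol.

Step 5
Reactants: 7 bicyclic keto ketal ether
Product: 9 bicyclic 3β-acetate, via lithium alkoxide 8 (not isolated)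
Conditions: LiBH(s-Bu)3, THF, −78 °C; then Ac2O, DMAP, −78 °C → rt
Reagents that add atoms: acetic anhydride, CC(=O)OC(C)=O
Why: Hydride reduction of the bridging ketone, expected from the open face above the two ring oxygens of the chair dioxane because the other face is screened by the axial C5 ketal ether, sets C3–O β (trans to C2–O and C4–O), and the alkoxide is acetylated in the same flask.

Step 6
Reactants: 9 bicyclic 3β-acetate
Product: 11 trans-4,5-O-isopropylidene allylic alcohol (C2–OH free), via triol 10 (not isolated)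
Conditions: CSA (cat.), MeOH, 0 °C → rt; evaporate; then 2,2-dimethoxypropane, acetone, rt
Reagents that add atoms: 2,2-dimethoxypropane, COC(C)(C)OC
Why: Acid-catalysed methanolysis removes the mixed ketal and the strained all-axial benzylidene acetal, and ketal exchange then caps the only vicinal diol (trans C4/C5) as its acetonide, because a 1,3-acetonide across C2/C4 would need an endo methyl group inside the bicycle.

Step 7
Reactants: 11 trans-4,5-O-isopropylidene allylic alcohol
Product: 12 epoxy alcohol (1,6α-epoxide, oxygen cis to C2–OH)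
Conditions: VO(acac)2 (5 mol %), t-BuOOH, CH2Cl2, 0 °C → rt
Reagents that add atoms: tert-butyl hydroperoxide, CC(C)(C)OO
Why: Vanadium-catalysed hydroxyl-directed epoxidation delivers oxygen to the alkene face syn to the allylic C2–OH (α), setting C1 and C6, while the β-face is also shielded by the C5 acetonide oxygen.

Step 8
Reactants: 12 epoxy alcohol
Product: 13 epoxy 2,3-diacetate acetonide
Conditions: Ac2O, pyridine, DMAP (cat.), CH2Cl2, 0 °C → rt
Reagents that add atoms: acetic anhydride, CC(=O)OC(C)=O
Why: DMAP-catalysed acetylation of the one remaining secondary alcohol.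

Step 9
Reactants: 13 epoxy 2,3-diacetate acetonide
Product: 14 target, [(1S,2R,3S,4R,5R,6S)-2,3-bis(acetyloxy)-4,5-dihydroxy-7-oxabicyclo[4.1.0]heptan-1-yl]methyl benzoate
Conditions: AcOH/H2O (4:1), rt
Reagents that add atoms: none
Why: The strained trans-fused acetonide hydrolyses under mild aqueous acid that should leave the esters and the epoxide, which is deactivated by its electron-withdrawing neighbours, intact.

**Compound list**

1 | but-2-yne-1,4-diol | OCC#CCO | starting material
2 | monobenzoate, 4-hydroxybut-2-yn-1-yl benzoate | OCC#CCOC(=O)c1ccccc1 | intermediate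
3 | ynal, 4-oxobut-2-yn-1-yl benzoate | O=CC#CCOC(=O)c1ccccc1 | intermediate
4 | ketone, 2-phenyl-1,3-dioxan-5-one | O=C1COC(c2ccccc2)OC1 | starting material
5 | keto-enal, (Z)-4-oxo-2-(5-oxo-2-phenyl-1,3-dioxan-4-yl)but-2-en-1-yl benzoate, side chain trans to phenyl | O=C1CO[C@H](c2ccccc2)O[C@H]1/C(COC(=O)c1ccccc1)=C\C=O | intermediate (not isolated)
6 | bicyclic hydroxy-enone, [(1R,3R,5S,8S)-8-hydroxy-9-oxo-3-phenyl-2,4-dioxabicyclo[3.3.1]non-6-en-6-yl]methyl benzoate (phenyl exo; C2–O and C4–O α, C5–OH β) | O=C1[C@H]3[C@@H](O)C=C(COC(=O)c2ccccc2)[C@@H]1O[C@@H](c1ccccc1)O3 | intermediate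
7 | bicyclic keto ketal ether, C5–O-(2-methoxypropan-2-yl) ether of the hydroxy-enone | O=C1[C@H]3[C@@H](OC(C)(C)OC)C=C(COC(=O)c2ccccc2)[C@@H]1O[C@@H](c1ccccc1)O3 | intermediate
8 | lithium 3β-alkoxide from reduction of the keto ketal ether | [Li+].[O-][C@H]1[C@H]3[C@@H](OC(C)(C)OC)C=C(COC(=O)c2ccccc2)[C@@H]1O[C@@H](c1ccccc1)O3 | intermediate (not isolated)
9 | bicyclic 3β-acetate (2α,4α-O-benzylidene, C5β ketal ether) | CC(=O)O[C@H]1[C@H]3[C@@H](OC(C)(C)OC)C=C(COC(=O)c2ccccc2)[C@@H]1O[C@@H](c1ccccc1)O3 | intermediate
10 | triol, (3β-acetoxy-2α,4α,5β-trihydroxycyclohex-6-en-1-yl)methyl benzoate (C1=C6 alkene) | CC(=O)O[C@H]1[C@H](O)[C@@H](O)C=C(COC(=O)c2ccccc2)[C@@H]1O | intermediate (not isolated)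
11 | trans-4α,5β-O-isopropylidene derivative of the triol, C2α–OH free | CC(=O)O[C@H]1[C@@H]2OC(C)(C)O[C@H]2C=C(COC(=O)c3ccccc3)[C@@H]1O | intermediate
12 | epoxy alcohol, 1,6α-epoxide of the acetonide (epoxide oxygen cis to C2–OH) | CC(=O)O[C@H]1[C@@H]2OC(C)(C)O[C@H]2[C@@H]3O[C@]3(COC(=O)c4ccccc4)[C@@H]1O | intermediate
13 | epoxy 2α,3β-diacetate acetonide | CC(=O)O[C@H]1[C@@H]2OC(C)(C)O[C@H]2[C@@H]3O[C@]3(COC(=O)c4ccccc4)[C@@H]1OC(C)=O | intermediate
14 | [(1S,2R,3S,4R,5R,6S)-2,3-bis(acetyloxy)-4,5-dihydroxy-7-oxabicyclo[4.1.0]heptan-1-yl]methyl benzoate | CC(=O)O[C@H]1[C@H](O)[C@@H](O)[C@@H]2O[C@]2(COC(=O)c2ccccc2)[C@@H]1OC(C)=O | target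

**Step count.** Total: 9 steps. Longest linear sequence: 9 steps (1 → 14); compound 4 is bought.

**Steps most likely to fail**

1. Step 3 (proposed new method). The enamine may add 1,2 to the aldehyde before it adds 1,4 to the alkyne, so the ring never closes, or the choice between the two α-carbons of 4 may be poorly controlled, giving low enantiomeric purity. Fallback, setting out from 3 and 4 and coming back at 6, makes the two bonds one after the other with known reactions. An (R)-proline-catalysed aldol (DMF, 4 °C) should give the anti-aldol adduct F1 (C4–C5 bond; C4 as in 6, C5 epimeric). TBSOTf/Et3N converts it to the bis-silyl compound F2 (silyl ether plus silyl enol ether towards C2). A cationic monovalent gold catalyst (Ph3PAuCl/AgSbF6, wet acetone) then effects the known 6-endo-dig carbocyclisation of the silyl enol ether onto the alkyne (C1–C2 bond) to give the bicyclic silyl ether F3. HF·pyridine frees the C5-epimeric alcohol F4, Mitsunobu inversion with chloroacetic acid (PPh3, DIAD) gives the chloroacetate F5, and thiourea/NaHCO3 in EtOH releases 6.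

2. Step 5. Hydride delivery to the bridging ketone may show poor facial selectivity, or attack from the wrong face may dominate. Fallback, setting out from 6 and coming back at 11, uses chelation instead of steric control. Narasaka–Prasad reduction of the free β-hydroxy ketone (Et2BOMe, NaBH4, THF/MeOH, −78 °C) should give the syn-1,3-diol F6. Selective silylation of the less hindered allylic C5–OH (TESCl, imidazole, −20 °C) gives the silyl ether F7, and Ac2O/DMAP gives the acetate F8, which under the conditions of step 6 gives 11.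

3. Step 6. The ketal exchange may be incomplete or place the acetonide elsewhere, and the acetyl group may migrate in the free triol under acid. Fallback, setting out from 9 and coming back at 14, replaces the acetonide by a silicon bridge. Brief aqueous TFA (THF, 0 °C) gives isolated triol 10. 1,3-Dichloro-1,1,3,3-tetraisopropyldisiloxane with imidazole in DMF should silylate the least hindered allylic C5–OH first and can then close only onto the neighbouring C4–OH, giving the disiloxane F9. VO(acac)2/t-BuOOH gives the epoxy alcohol F10 and Ac2O/pyridine/DMAP gives the diacetate F11. HF·pyridine in THF then frees 14.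

Further compounds
F1 | step 3 | anti-aldol adduct, 4-[4-(benzoyloxy)-1-hydroxybut-2-yn-1-yl]-2-phenyl-1,3-dioxan-5-one (C4 as in 6, C5 epimeric) | O=C1CO[C@@H](c2ccccc2)O[C@@H]1[C@H](O)C#CCOC(=O)c1ccccc1
F2 | step 3 | bis-silyl compound (TBS ether at C5–O, TBS enol ether C3=C2) | CC(C)(C)[Si](C)(C)OC1=CO[C@@H](c2ccccc2)O[C@@H]1[C@H](O[Si](C)(C)C(C)(C)C)C#CCOC(=O)c1ccccc1
F3 | step 3 | bicyclic silyl ether, C5-epimer of 6 as its TBS ether | O=C1[C@H]3[C@H](O[Si](C)(C)C(C)(C)C)C=C(COC(=O)c2ccccc2)[C@@H]1O[C@@H](c1ccccc1)O3
F4 | step 3 | C5-epimeric alcohol (C5–OH α) | O=C1[C@H]3[C@H](O)C=C(COC(=O)c2ccccc2)[C@@H]1O[C@@H](c1ccccc1)O3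
F5 | step 3 | C5β chloroacetate of 6 | O=C1[C@H]3[C@@H](OC(=O)CCl)C=C(COC(=O)c2ccccc2)[C@@H]1O[C@@H](c1ccccc1)O3
F6 | step 5 | syn-1,3-diol (C3β–OH, C5β–OH, benzylidene intact) | O[C@H]1[C@H]3[C@@H](O)C=C(COC(=O)c2ccccc2)[C@@H]1O[C@@H](c1ccccc1)O3
F7 | step 5 | C5-O-triethylsilyl ether of F6 | O[C@H]1[C@H]3[C@@H](O[Si](CC)(CC)CC)C=C(COC(=O)c2ccccc2)[C@@H]1O[C@@H](c1ccccc1)O3
F8 | step 5 | C3β acetate of F7 | CC(=O)O[C@H]1[C@H]3[C@@H](O[Si](CC)(CC)CC)C=C(COC(=O)c2ccccc2)[C@@H]1O[C@@H](c1ccccc1)O3
F9 | step 6 | 4,5-O-(tetraisopropyldisiloxane-1,3-diyl) derivative of 10 | CC(=O)O[C@H]1[C@@H]2O[Si](C(C)C)(C(C)C)O[Si](C(C)C)(C(C)C)O[C@H]2C=C(COC(=O)c3ccccc3)[C@@H]1O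
F10 | step 6 | 1,6α-epoxide of F9 | CC(=O)O[C@H]1[C@@H]2O[Si](C(C)C)(C(C)C)O[Si](C(C)C)(C(C)C)O[C@H]2[C@@H]3O[C@]3(COC(=O)c4ccccc4)[C@@H]1O
F11 | step 6 | 2,3-diacetate of F10 | CC(=O)O[C@H]1[C@@H]2O[Si](C(C)C)(C(C)C)O[Si](C(C)C)(C(C)C)O[C@H]2[C@@H]3O[C@]3(COC(=O)c4ccccc4)[C@@H]1OC(C)=O
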